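## Retrosynthetic overview

1. Numbering (decalin): C1 dienoic acid, C2 butenyl, C3(Me)=C4, C4a/C8a cis fusion, C7 OSO3H, C8 Me; ring A = C1–C4/C4a/C8a, ring B = C4a/C5–C8/C8a. Endgame: sulfate and acid from a hydroxy dienoate; dienoate from a C1 vinyl group (cross-metathesis, Wittig); C7–OH from a C7 ketone.
2. C2–butenyl bond and the C3=C4 double bond: carbamate-directed syn-SN2′ substitution of a C4 allylic oxygen, itself obtained from a C4 ketone.
3. Key disconnection: ring B from the four-membered ring C4a–C7–C8–C8a that carries OH and vinyl (future C6, C5) on C7. Enabling feature: the C7 oxygen and C4 (alkene carbon of ring A, carried as a ketone) are 1,3-related across ring-fusion carbon C4a, so C4a–C7 is an aldol bond inside a strained ring; retro-aldol cleavage and Michael re-closure onto the vinyl ketone insert C5–C6.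
4. Cyclobutanone plus ring A from a Diels–Alder reaction of cyclobut-2-enone with a 1-acetoxy-4-silyloxy-3-methylbutadiene (a six-membered enone dienophile could put the carbonyl only on C5 or C8, never on C7); C1 vinyl by allylic substitution with inversion; C8 methyl by enolate alkylation.
5. Ring order: ring A and the four-membered ring together (step 3), ring B last, by two-carbon expansion of the four-membered ring (step 9).

Key step: step 9

Convention: β is the face of H-4a and H-8a. In the bicyclo[4.2.0]octenes C1/C6 are the later C8a/C4a, C2–C5 the later C1–C4, and C7, C8 keep their numbers; decalins use the target numbering.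

Assumption: of the two available antipodes of the oxazaborolidinium catalyst in step 3, the one that gives 5 in the configuration drawn is used (the (R)-prolinol-derived catalyst is written); the sense of induction is to be confirmed on 5.

## Route

Step 1
Reactants: 1 (2E)-4-acetoxy-2-methylbut-2-enal
Product: 2 (1E,3E)-4-[(tert-butyldimethylsilyl)oxy]-3-methylbuta-1,3-dien-1-yl acetate
Conditions: TBSOTf (1.2 equiv), Et3N (2 equiv), Et2O, 0 → 25 °C
Reagents that add atoms: tert-butyldimethylsilyl trifluoromethanesulfonate, CC(C)(C)[Si](C)(C)OS(=O)(=O)C(F)(F)F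
Why: Soft enolisation of the enal (O-silylation, then γ-deprotonation at the acetoxy-bearing CH2 by Et3N) is the standard entry to 1-silyloxy-1,3-dienes and should give the (1E,3E)-diene, the only isomer that can reach the s-cis geometry with both oxygens outside.

Step 2
Reactants: 3 3-bromocyclobutan-1-one
Product: 4 cyclobut-2-en-1-one
Conditions: n-Bu3N (1.1 equiv), neat, 25 °C, vacuum transfer into a cold trap
Reagents that add atoms: none
Why: β-Elimination (E1cB) of HBr from the β-bromo ketone by a hindered tertiary amine should give the strained enone, which is distilled away from the non-volatile ammonium salt.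

Step 3
Reactants: 2 (1E,3E)-4-[(tert-butyldimethylsilyl)oxy]-3-methylbuta-1,3-dien-1-yl acetate; 4 cyclobut-2-en-1-one
Product: 5 5-[(tert-butyldimethylsilyl)oxy]-4-methyl-7-oxobicyclo[4.2.0]oct-3-en-2-yl acetate (cis-fused; 2-OAc, 5-OTBS and the four-membered ring all α)
Conditions: oxazaborolidinium triflimide from (R)-α,α-diphenylprolinol, tri-o-tolylboroxine and HNTf2 (20 mol %), CH2Cl2, −78 °C
Reagents that add atoms: none
Why: Lewis-acid-catalysed Diels–Alder reaction in which the strain-activated enone reacts with the diene so that the terminus bearing the stronger donor (OTBS) bonds to the α-carbon of the enone (ortho rule, which puts the later C4 on the carbonyl-bearing fusion carbon), the endo transition state sets OTBS, OAc and the four-membered ring all cis, and the chiral cation bound to the carbonyl oxygen selects the enone face and hence the absolute configuration.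

Step 4
Reactants: 5 5-[(tert-butyldimethylsilyl)oxy]-4-methyl-7-oxobicyclo[4.2.0]oct-3-en-2-yl acetate
Product: 6 5-[(tert-butyldimethylsilyl)oxy]-2-ethenyl-4-methylbicyclo[4.2.0]oct-3-en-7-one (2-vinyl β, trans to the four-membered ring)
Conditions: Pd2(dba)3 (2.5 mol %), LiCl (3 equiv), DMF, 25 °C
Reagents that add atoms: tributyl(vinyl)stannane, C=C[Sn](CCCC)(CCCC)CCCC
Why: Stille-type allylic cross-coupling in which zerovalent palladium ionises the allylic acetate with inversion from the convex β face and then transfers the vinyl group with retention to the less hindered allyl terminus, so that net inversion places the vinyl group cis to H-8a, a relationship the endo cycloaddition could not give.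

Step 5
Reactants: 6 5-[(tert-butyldimethylsilyl)oxy]-2-ethenyl-4-methylbicyclo[4.2.0]oct-3-en-7-one
Product: 7 5-[(tert-butyldimethylsilyl)oxy]-2-ethenyl-4,8-dimethylbicyclo[4.2.0]oct-3-en-7-one (8-Me β, cis to H-8a)
Conditions: LiN(SiMe3)2 (1.05 equiv), THF, −78 °C; MeI (3 equiv), DMPU, −78 → −40 °C
Reagents that add atoms: iodomethane, CI
Why: Kinetic enolate alkylation in which the hindered amide removes a proton from the only α-methylene (C8) and not from the ring-fusion methine, and iodomethane enters from the convex face of the bicycle, which sets C8 in what is also the more stable configuration on the four-membered ring.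

Step 6
Reactants: 7 5-[(tert-butyldimethylsilyl)oxy]-2-ethenyl-4,8-dimethylbicyclo[4.2.0]oct-3-en-7-one
Product: 8 5-[(tert-butyldimethylsilyl)oxy]-2,7-diethenyl-4,8-dimethylbicyclo[4.2.0]oct-3-en-7-ol (7-vinyl drawn β)
Conditions: CH2=CHMgBr (1.5 equiv), THF, −78 °C; aq NH4Cl
Reagents that add atoms: vinylmagnesium bromide, C=C[Mg]Br
Why: Grignard 1,2-addition to the strained, highly electrophilic cyclobutanone supplies the two carbons that become C6 and C5, and the configuration created at C7 is immaterial because C7 returns to sp2 in step 9.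

Step 7
Reactants: 8 5-[(tert-butyldimethylsilyl)oxy]-2,7-diethenyl-4,8-dimethylbicyclo[4.2.0]oct-3-en-7-ol
Product: 9 2,7-diethenyl-4,8-dimethylbicyclo[4.2.0]oct-3-ene-5,7-diol
Conditions: Bu4NF (1.2 equiv), THF, 0 → 25 °C
Reagents that add atoms: none
Why: Fluoride-mediated desilylation frees the secondary allylic alcohol, and since no carbonyl group is present at this stage the tertiary cyclobutanol cannot fragment.

Step 8
Reactants: 9 2,7-diethenyl-4,8-dimethylbicyclo[4.2.0]oct-3-ene-5,7-diol
Product: 10 2,7-diethenyl-7-hydroxy-4,8-dimethylbicyclo[4.2.0]oct-3-en-5-one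
Conditions: MnO2 (20 equiv), CH2Cl2, 25 °C; filtration, used at once
Reagents that add atoms: none
Why: Chemoselective allylic oxidation in which MnO2 oxidises only the secondary allylic alcohol (the tertiary carbinol has no carbinol hydrogen) under neutral conditions that should leave the strained β-hydroxy ketone intact.

Step 9
Reactants: 10 2,7-diethenyl-7-hydroxy-4,8-dimethylbicyclo[4.2.0]oct-3-en-5-one
Product: 14 cis-fused 7-[(tert-butyldimethylsilyl)oxy]-1-ethenyl-3,8-dimethyl-4a,5,8,8a-tetrahydronaphthalen-4(1H)-one, via potassium alkoxide 11 (not isolated), via ring-opened potassium dienolate 12 (not isolated), via potassium enolate 13 (not isolated)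
Conditions: KN(SiMe3)2 (1.05 equiv), THF, −78 → −40 °C; t-BuMe2SiCl (1.3 equiv), −78 → 0 °C
Reagents that add atoms: tert-butyldimethylsilyl chloride, CC(C)(C)[Si](C)(C)Cl
Why: Deprotonation gives alkoxide 11, whose C7–C4a bond is the aldol bond of a β-hydroxy ketone held in a four-membered ring, so strain-driven retro-aldol cleavage should deliver the cross-conjugated dienolate 12 (nucleophilic only at C4a) with the freshly unmasked vinyl ketone on C8a. Intramolecular Michael addition of C4a to the terminal carbon C5 (6-endo-trig) then closes ring B and gives the regiodefined C6=C7 enolate 13, which is silylated on oxygen; overall the ring C4a–C7–C8–C8a grows by C5 and C6 in a formal 1,3-shift. The closest known reaction types are the retro-aldol opening of cyclobutanols (De Mayo reaction) and the intramolecular Michael step of a Robinson-type annulation, coupled here as an alkoxide-accelerated two-carbon ring expansion. The only new stereocentre, C4a, is controlled by C8a: the bond must form perpendicular to the enolate plane from the face that carries the tether (pseudoaxial C8a–C8 bond), which gives the cis fusion, while C1, C8 and C8a pass through unchanged. The step needs site selectivity (C4a rather than C2 or an intermolecular partner), which the cross-conjugated enolate and the six-membered transition state secure, and it is stereoconvergent in C7, since both carbinol epimers and any re-closure of 12 to 11 funnel into the same enolate. Stoichiometric base, low temperature and the silyl quench are chosen so that neither C4a (α to the C4 ketone) nor C8 equilibrates, and the silyl enol ether masks the C7 ketone for steps 10 to 12.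

Step 10
Reactants: 14 cis-fused 7-[(tert-butyldimethylsilyl)oxy]-1-ethenyl-3,8-dimethyl-4a,5,8,8a-tetrahydronaphthalen-4(1H)-one
Product: 15 7-[(tert-butyldimethylsilyl)oxy]-1-ethenyl-3,8-dimethyl-1,4,4a,5,8,8a-hexahydronaphthalen-4-ol (4-OH α)
Conditions: i-Bu2AlH (1.2 equiv), toluene, −78 °C; Rochelle salt work-up
Reagents that add atoms: none
Why: 1,2-Reduction of the enone by an aluminium hydride, in which hydride should arrive from the convex β face of the cis-fused bicycle (anti to the C4a–C5 bond) to give the 4α allylic alcohol, while the silyl enol ether and the vinyl group are inert.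

Step 11
Reactants: 15 7-[(tert-butyldimethylsilyl)oxy]-1-ethenyl-3,8-dimethyl-1,4,4a,5,8,8a-hexahydronaphthalen-4-ol
Product: 16 N-phenylcarbamate of 15 (4-OC(O)NHPh α)
Conditions: PhNCO (1.5 equiv), Et3N, DMAP (cat.), CH2Cl2, 25 °C
Reagents that add atoms: phenyl isocyanate, O=C=Nc1ccccc1
Why: Carbamoylation of the secondary alcohol by the isocyanate installs a group that is both the leaving group and the internal ligand for copper in the next step.

Step 12
Reactants: 16 N-phenylcarbamate of 15
Product: 18 2-[(2E)-but-2-en-2-yl]-1-ethenyl-3,8-dimethyl-1,2,4a,5,6,8a-hexahydronaphthalen-7(8H)-one (cis-fused; 1-vinyl β, 2-butenyl α, 8-Me β), via silyl enol ether 17 (not isolated)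
Conditions: MeLi (1.0 equiv), THF, −78 °C; CuI (1.0 equiv), 0 °C; (E)-MeCH=C(Me)Li [from (E)-2-bromobut-2-ene and t-BuLi (2 equiv), Et2O, −78 °C], −78 → 25 °C; then 1 M HCl, THF, 0 °C
Reagents that add atoms: (E)-but-2-en-2-yllithium, C/C=C(\C)[Li], made in the flask from (E)-2-bromobut-2-ene, C/C=C(\C)Br
Why: Carbamate-directed syn-SN2′ allylic substitution in which the N-metalated carbamate holds the mixed alkenyl(amido)cuprate and delivers the butenyl group, with retention of its geometry, to C2 on the α face of the leaving group and anti to the 1β-vinyl group, which sets C2 and moves the double bond to C3=C4; the acidic work-up then hydrolyses the silyl enol ether by protonation at C6, which touches no stereocentre.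

Step 13
Reactants: 18 2-[(2E)-but-2-en-2-yl]-1-ethenyl-3,8-dimethyl-1,2,4a,5,6,8a-hexahydronaphthalen-7(8H)-one
Product: 19 2-[(2E)-but-2-en-2-yl]-1-ethenyl-3,8-dimethyl-1,2,4a,5,6,7,8,8a-octahydronaphthalen-7-ol (7-OH β, cis to 8-Me)
Conditions: Li (excess), NH3(l)/THF, EtOH (3 equiv), −78 °C; NH4Cl
Reagents that add atoms: none
Why: Dissolving-metal reduction, which gives the thermodynamically preferred equatorial alcohol through the ketyl; in the conformer that keeps the C1 and C2 substituents equatorial the 8-methyl is axial and the equatorial C7–OH is the required 7β epimer, the isolated alkenes are not reduced, and the proton source limits amide-mediated epimerisation at C8.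

Step 14
Reactants: 19 2-[(2E)-but-2-en-2-yl]-1-ethenyl-3,8-dimethyl-1,2,4a,5,6,7,8,8a-octahydronaphthalen-7-ol
Product: 20 (2E)-3-[2-((2E)-but-2-en-2-yl)-7-hydroxy-3,8-dimethyl-1,2,4a,5,6,7,8,8a-octahydronaphthalen-1-yl]prop-2-enal
Conditions: crotonaldehyde (5 equiv), second-generation Hoveyda–Grubbs catalyst RuCl2(H2IMes)(=CH-C6H4-2-O-i-Pr) (5 mol %), CH2Cl2, 40 °C
Reagents that add atoms: (E)-but-2-enal, C/C=C/C=O
Why: Olefin cross-metathesis in which only the monosubstituted vinyl group engages the ruthenium carbene (both trisubstituted alkenes are unreactive) and coupling with the electron-poor partner should give the (E)-enal with loss of propene.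

Step 15
Reactants: 20 (2E)-3-[2-((2E)-but-2-en-2-yl)-7-hydroxy-3,8-dimethyl-1,2,4a,5,6,7,8,8a-octahydronaphthalen-1-yl]prop-2-enal
Product: 21 ethyl (2E,4E)-5-[2-((2E)-but-2-en-2-yl)-7-hydroxy-3,8-dimethyl-1,2,4a,5,6,7,8,8a-octahydronaphthalen-1-yl]penta-2,4-dienoate
Conditions: Ph3P=CHCO2Et (1.5 equiv), CH2Cl2, 25 °C
Reagents that add atoms: ethyl 2-(triphenylphosphoranylidene)acetate, CCOC(=O)C=P(c1ccccc1)(c1ccccc1)c1ccccc1
Why: Wittig olefination with a stabilised ylide should give the (2E,4E)-dienoate under neutral conditions that do not epimerise C1.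

Step 16
Reactants: 21 ethyl (2E,4E)-5-[2-((2E)-but-2-en-2-yl)-7-hydroxy-3,8-dimethyl-1,2,4a,5,6,7,8,8a-octahydronaphthalen-1-yl]penta-2,4-dienoate
Product: 22 pyridinium salt of the 7-O-sulfate of 21
Conditions: SO3·pyridine (5 equiv), pyridine, 25 °C
Reagents that add atoms: sulfur trioxide–pyridine complex, O=S(=O)([O-])[n+]1ccccc1
Why: O-Sulfation of the secondary alcohol by the SO3–amine complex gives the sulfate monoester as its pyridinium salt, and the ester group keeps the carboxyl function from forming a mixed anhydride.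

Step 17
Reactants: 22 pyridinium salt of the 7-O-sulfate of 21
Product: 23 the target, (2E,4E)-5-[2-((2E)-but-2-en-2-yl)-3,8-dimethyl-7-(sulfooxy)-1,2,4a,5,6,7,8,8a-octahydronaphthalen-1-yl]penta-2,4-dienoic acid
Conditions: LiOH (3 equiv), THF/H2O, 0 → 25 °C; then 1 M HCl to pH 2 at 0 °C, rapid extraction
Reagents that add atoms: lithium hydroxide, [Li+].[OH-]
Why: Saponification of the ethyl ester, to which the monoanionic alkyl sulfate is inert, followed by cold acidification should give the target as the free acid.

## Compound list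

1 | (2E)-4-acetoxy-2-methylbut-2-enal | CC(=O)OC/C=C(\C)C=O | starting material
2 | (1E,3E)-4-[(tert-butyldimethylsilyl)oxy]-3-methylbuta-1,3-dien-1-yl acetate | CC(=O)O/C=C/C(C)=C/O[Si](C)(C)C(C)(C)C | intermediate
3 | 3-bromocyclobutan-1-one | O=C1CC(Br)C1 | starting material
4 | cyclobut-2-en-1-one | O=C1C=CC1 | intermediate
5 | 5-[(tert-butyldimethylsilyl)oxy]-4-methyl-7-oxobicyclo[4.2.0]oct-3-en-2-yl acetate (all-cis endo adduct) | C1=C(C)[C@@H](O[Si](C)(C)C(C)(C)C)[C@H]2C(=O)C[C@H]2[C@H]1OC(C)=O | intermediate
6 | 5-[(tert-butyldimethylsilyl)oxy]-2-ethenyl-4-methylbicyclo[4.2.0]oct-3-en-7-one | C1=C(C)[C@@H](O[Si](C)(C)C(C)(C)C)[C@H]2C(=O)C[C@H]2[C@@H]1C=C | intermediate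
7 | 5-[(tert-butyldimethylsilyl)oxy]-2-ethenyl-4,8-dimethylbicyclo[4.2.0]oct-3-en-7-one | C1=C(C)[C@@H](O[Si](C)(C)C(C)(C)C)[C@H]2C(=O)[C@H](C)[C@H]2[C@@H]1C=C | intermediate
8 | 5-[(tert-butyldimethylsilyl)oxy]-2,7-diethenyl-4,8-dimethylbicyclo[4.2.0]oct-3-en-7-ol | C1=C(C)[C@@H](O[Si](C)(C)C(C)(C)C)[C@H]2[C@](O)(C=C)[C@H](C)[C@H]2[C@@H]1C=C | intermediate
9 | 2,7-diethenyl-4,8-dimethylbicyclo[4.2.0]oct-3-ene-5,7-diol | C1=C(C)[C@@H](O)[C@H]2[C@](O)(C=C)[C@H](C)[C@H]2[C@@H]1C=C | intermediate
10 | 2,7-diethenyl-7-hydroxy-4,8-dimethylbicyclo[4.2.0]oct-3-en-5-one | C1=C(C)C(=O)[C@H]2[C@](O)(C=C)[C@H](C)[C@H]2[C@@H]1C=C | intermediate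
11 | potassium alkoxide of 10 | C1=C(C)C(=O)[C@H]2[C@]([O-])(C=C)[C@H](C)[C@H]2[C@@H]1C=C.[K+] | intermediate
12 | potassium 4-ethenyl-6-methyl-3-[3-oxopent-4-en-2-yl]cyclohexa-1,5-dien-1-olate | C=CC(=O)[C@H](C)[C@@H]1C=C([O-])C(C)=C[C@H]1C=C.[K+] | intermediate
13 | potassium cis-1-ethenyl-3,8-dimethyl-4-oxo-1,4,4a,5,8,8a-hexahydronaphthalen-7-olate | C1=C(C)C(=O)[C@H]2CC=C([O-])[C@H](C)[C@H]2[C@@H]1C=C.[K+] | intermediate
14 | cis-7-[(tert-butyldimethylsilyl)oxy]-1-ethenyl-3,8-dimethyl-4a,5,8,8a-tetrahydronaphthalen-4(1H)-one | C1=C(C)C(=O)[C@H]2CC=C(O[Si](C)(C)C(C)(C)C)[C@H](C)[C@H]2[C@@H]1C=C | intermediate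
15 | 7-[(tert-butyldimethylsilyl)oxy]-1-ethenyl-3,8-dimethyl-1,4,4a,5,8,8a-hexahydronaphthalen-4-ol (4α-OH) | C1=C(C)[C@@H](O)[C@H]2CC=C(O[Si](C)(C)C(C)(C)C)[C@H](C)[C@H]2[C@@H]1C=C | intermediate
16 | N-phenylcarbamate of 15 | C1=C(C)[C@@H](OC(=O)Nc3ccccc3)[C@H]2CC=C(O[Si](C)(C)C(C)(C)C)[C@H](C)[C@H]2[C@@H]1C=C | intermediate
17 | {[2-((2E)-but-2-en-2-yl)-1-ethenyl-3,8-dimethyl-1,2,4a,5,8,8a-hexahydronaphthalen-7-yl]oxy}(tert-butyl)dimethylsilane | C/C=C(\C)[C@H]1C(C)=C[C@H]2CC=C(O[Si](C)(C)C(C)(C)C)[C@H](C)[C@H]2[C@@H]1C=C | intermediate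
18 | 2-[(2E)-but-2-en-2-yl]-1-ethenyl-3,8-dimethyl-1,2,4a,5,6,8a-hexahydronaphthalen-7(8H)-one | C/C=C(\C)[C@H]1C(C)=C[C@H]2CCC(=O)[C@H](C)[C@H]2[C@@H]1C=C | intermediate
19 | 2-[(2E)-but-2-en-2-yl]-1-ethenyl-3,8-dimethyl-1,2,4a,5,6,7,8,8a-octahydronaphthalen-7-ol (7β-OH) | C/C=C(\C)[C@H]1C(C)=C[C@H]2CC[C@H](O)[C@H](C)[C@H]2[C@@H]1C=C | intermediate
20 | (2E)-3-[2-((2E)-but-2-en-2-yl)-7-hydroxy-3,8-dimethyl-1,2,4a,5,6,7,8,8a-octahydronaphthalen-1-yl]prop-2-enal | C/C=C(\C)[C@H]1C(C)=C[C@H]2CC[C@H](O)[C@H](C)[C@H]2[C@@H]1/C=C/C=O | intermediate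
21 | ethyl (2E,4E)-5-[2-((2E)-but-2-en-2-yl)-7-hydroxy-3,8-dimethyl-1,2,4a,5,6,7,8,8a-octahydronaphthalen-1-yl]penta-2,4-dienoate | C/C=C(\C)[C@H]1C(C)=C[C@H]2CC[C@H](O)[C@H](C)[C@H]2[C@@H]1/C=C/C=C/C(=O)OCC | intermediate
22 | pyridinium salt of the 7-O-sulfate of 21 | C/C=C(\C)[C@H]1C(C)=C[C@H]2CC[C@H](OS(=O)(=O)[O-])[C@H](C)[C@H]2[C@@H]1/C=C/C=C/C(=O)OCC.c1cc[nH+]cc1 | intermediate
23 | (2E,4E)-5-[2-((2E)-but-2-en-2-yl)-3,8-dimethyl-7-(sulfooxy)-1,2,4a,5,6,7,8,8a-octahydronaphthalen-1-yl]penta-2,4-dienoic acid | C/C=C(\C)[C@H]1C(C)=C[C@H]2CC[C@H](OS(=O)(=O)O)[C@H](C)[C@H]2[C@@H]1/C=C/C=C/C(=O)O | target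

## Step count and risks

Total step count: 17. Longest linear sequence: 16 steps (1 → 23; the branch from 3 is equally long).

**Step 9 (key step).** After the C–C cleavage the potassium enolates may exchange protons faster than they cyclise or are silylated. This would epimerise C4a towards the trans-fused series or shift the ring A double bond by γ-deprotonation at C1; intermolecular Michael addition of 12 is the other leak. The fallback sets out from 10 and returns at 14; it separates fragmentation from ring closure and forms the C–C bond from a neutral species. Compound 10 is treated with KN(SiMe3)2 in the presence of t-BuMe2SiCl (internal quench, THF, −100 °C), so that the dienolate is silylated on oxygen as soon as the four-membered ring opens. This should give the ring-opened silyl dienol ether tert-butyl({4-ethenyl-6-methyl-3-[3-oxopent-4-en-2-yl]cyclohexa-1,5-dien-1-yl}oxy)dimethylsilane F1. A catalytic amount of HNTf2 (CH2Cl2, −78 °C) then promotes an intramolecular Mukaiyama–Michael addition with silyl transfer to the new enol ether. This closes ring B under the same stereoelectronic control and should deliver 14 without any free enolate.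

**Step 12.** The alkenyl ligand may transfer poorly from the mixed amidocuprate, or the directing effect may be lost so that substitution occurs anti or without allylic transposition. The fallback sets out from 15 and returns at 18; the leaving group is inverted instead of used as a director. Mitsunobu esterification of 15 with pyridine-2-carboxylic acid (PPh3, DIAD, THF) should give the 4β-ester, 7-[(tert-butyldimethylsilyl)oxy]-1-ethenyl-3,8-dimethyl-1,4,4a,5,8,8a-hexahydronaphthalen-4-yl pyridine-2-carboxylate F2. (E)-But-2-en-2-ylmagnesium bromide with CuBr·SMe2 (THF, −40 °C) then effects a chelation-activated anti-SN2′ substitution. This again puts the butenyl group on the α face of C2 and gives 17, which the acidic work-up of step 12 hydrolyses to 18. If step 10 were to give the 4β-alcohol instead, direct acylation would lead to F2 as well.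

**Step 3.** The doubly oxygenated diene may be ionised or desilylated by the strongly acidic catalyst, the two oxygenated termini may compete for the regiochemistry, or the small enone may be poorly face-differentiated. The fallback sets out from 1 and returns at 6; stereocontrol is moved from the catalyst to the diene. Methanolysis of 1 (K2CO3, MeOH, 0 °C) gives (2E)-4-hydroxy-2-methylbut-2-enal F3. Esterification with (R)-2-methoxy-2-phenylacetic acid (DCC, DMAP) gives (2E)-3-methyl-4-oxobut-2-en-1-yl (2R)-2-methoxy-2-phenylacetate F4. Silylation as in step 1 gives the chiral diene (1E,3E)-4-[(tert-butyldimethylsilyl)oxy]-3-methylbuta-1,3-dien-1-yl (2R)-2-methoxy-2-phenylacetate F5, in which the phenyl ring shields one diene face. Uncatalysed cycloaddition with 4 (toluene, 25 °C) and separation from the minor diastereomer should give 5-[(tert-butyldimethylsilyl)oxy]-4-methyl-7-oxobicyclo[4.2.0]oct-3-en-2-yl (2R)-2-methoxy-2-phenylacetate F6. The auxiliary ester then serves as the allylic leaving group under the conditions of step 4, which gives 6.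

## Further compounds

F1 | step 9 | tert-butyl({4-ethenyl-6-methyl-3-[3-oxopent-4-en-2-yl]cyclohexa-1,5-dien-1-yl}oxy)dimethylsilane | C=CC(=O)[C@H](C)[C@@H]1C=C(O[Si](C)(C)C(C)(C)C)C(C)=C[C@H]1C=C
F2 | step 12 | 7-[(tert-butyldimethylsilyl)oxy]-1-ethenyl-3,8-dimethyl-1,4,4a,5,8,8a-hexahydronaphthalen-4-yl pyridine-2-carboxylate (4β) | C1=C(C)[C@H](OC(=O)c3ccccn3)[C@H]2CC=C(O[Si](C)(C)C(C)(C)C)[C@H](C)[C@H]2[C@@H]1C=C
F3 | step 3 | (2E)-4-hydroxy-2-methylbut-2-enal | OC/C=C(\C)C=O
F4 | step 3 | (2E)-3-methyl-4-oxobut-2-en-1-yl (2R)-2-methoxy-2-phenylacetate | CO[C@@H](C(=O)OC/C=C(\C)C=O)c1ccccc1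
F5 | step 3 | (1E,3E)-4-[(tert-butyldimethylsilyl)oxy]-3-methylbuta-1,3-dien-1-yl (2R)-2-methoxy-2-phenylacetate | CO[C@@H](C(=O)O/C=C/C(C)=C/O[Si](C)(C)C(C)(C)C)c1ccccc1
F6 | step 3 | 5-[(tert-butyldimethylsilyl)oxy]-4-methyl-7-oxobicyclo[4.2.0]oct-3-en-2-yl (2R)-2-methoxy-2-phenylacetate | C1=C(C)[C@@H](O[Si](C)(C)C(C)(C)C)[C@H]2C(=O)C[C@H]2[C@H]1OC(=O)[C@H](OC)c1ccccc1
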